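Cuts, in retrosynthetic order: N4–H and N9–H are masked as tert-butyl carbamates. The two aryl C3–OH bonds are then cut together, one on each ring, followed by the two amide bonds N1–C(=O) and N12–C(=O). This leaves spermine and 3-(4-hydroxyphenyl)propanoic acid.
Enabling feature: each benzene ring carries the propanoyl chain at C1, one OH at C4 (para to the chain) and the other OH at C3 (ortho to the first OH, meta to the chain). In a 4-hydroxyphenyl ring C3 and C5 are equivalent and C1 is occupied, so oxygen delivered next to the phenol OH can end up in only one place.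
Forward: spermine is trifluoroacetylated at N1/N12, Boc-protected at N4/N9 and unmasked. Both primary amines are then acylated in one operation with the N-hydroxysuccinimide ester of the phenol acid.
Both phenol rings are next oxidised with IBX to ortho-quinones and reduced in the same flask to catechols, and acid then removes the Boc groups. The air-sensitive catechols exist only in the last two steps and need no protection.
No ring is built (both benzene rings are bought). The target has no stereocentre and no double-bond geometry, so no stereocontrol is required.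

Key step: step 5

Assumption: the target is taken as the neutral compound of the SMILES, so the last step ends with an exact neutralisation; in solution this compound will sit partly as its ammonium catecholate tautomer.

Step 1
Reactants: 1 spermine; 2 ethyl trifluoroacetate; 3 di-tert-butyl dicarbonate
Product: 5 N4,N9-bis(tert-butoxycarbonyl)-N1,N12-bis(trifluoroacetyl)spermine, via N1,N12-bis(trifluoroacetyl)spermine 4 (not isolated)
Conditions: CF3CO2Et (2.0 equiv), MeOH, −78 → 0 °C; then Boc2O (2.5 equiv), 0 °C → rt, same flask; silica gel
Reagents that add atoms: ethyl trifluoroacetate (2), CCOC(=O)C(F)(F)F; di-tert-butyl dicarbonate (3), CC(C)(C)OC(=O)OC(=O)OC(C)(C)C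
Why: Aminolysis of the mild acyl donor 2 at low temperature takes place only at the two unhindered primary nitrogens (chemoselective N-trifluoroacetylation of a polyamine), and the two secondary nitrogens that stay basic are then converted into tert-butyl carbamates by 3 in the same flask (N-Boc protection), which makes every component neutral and separable on silica gel.

Step 2
Reactants: 5 N4,N9-bis(tert-butoxycarbonyl)-N1,N12-bis(trifluoroacetyl)spermine
Product: 6 N4,N9-bis(tert-butoxycarbonyl)spermine (di-tert-butyl butane-1,4-diylbis[(3-aminopropyl)carbamate])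
Conditions: NH3 (7 M in MeOH, excess), closed flask, rt
Reagents that add atoms: none
Why: The strongly electrophilic trifluoroacetamide carbonyl undergoes ammonolysis at room temperature (standard trifluoroacetamide cleavage), whereas tert-butyl carbamates do not react with ammonia, so only N1 and N12 are set free.

Step 3
Reactants: 7 3-(4-hydroxyphenyl)propanoic acid; 8 N-hydroxysuccinimide
Product: 9 2,5-dioxopyrrolidin-1-yl 3-(4-hydroxyphenyl)propanoate (the N-hydroxysuccinimide ester of 7)
Conditions: DCC (1.05 equiv), THF, 0 °C → rt; filter
Reagents that add atoms: N-hydroxysuccinimide (8), ON1C(=O)CCC1=O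
Why: Carbodiimide activation gives the O-acylisourea, which the acidic and highly nucleophilic N–OH group of 8 intercepts faster than the phenol can (active-ester formation by DCC coupling), so the phenol needs no protecting group.

Step 4
Reactants: 6 N4,N9-bis(tert-butoxycarbonyl)spermine; 9 2,5-dioxopyrrolidin-1-yl 3-(4-hydroxyphenyl)propanoate
Product: 10 N4,N9-bis(tert-butoxycarbonyl)-N1,N12-bis[3-(4-hydroxyphenyl)propanoyl]spermine
Conditions: 9 (2.1 equiv), iPr2NEt (2.2 equiv), CH2Cl2–DMF, 0 °C → rt
Reagents that add atoms: none
Why: Aminolysis of an N-hydroxysuccinimide ester (active-ester amide coupling) is far faster at the two aliphatic primary amines than at a neutral phenol, the carbamate nitrogens are inert, and the twofold symmetry of 6 lets both amide bonds form in one operation.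

Step 5
Reactants: 10 N4,N9-bis(tert-butoxycarbonyl)-N1,N12-bis[3-(4-hydroxyphenyl)propanoyl]spermine; 11 2-iodoxybenzoic acid (IBX)
Product: 13 N4,N9-bis(tert-butoxycarbonyl)kukoamine A (N4,N9-bis(tert-butoxycarbonyl)-N1,N12-bis[3-(3,4-dihydroxyphenyl)propanoyl]spermine), via bis(ortho-quinone) 12 (not isolated)
Conditions: IBX (2.4 equiv), MeOH, −25 → 0 °C, Ar, dark, until 10 is consumed; then Na2S2O4 (5 equiv) in degassed H2O, 0 °C → rt, same flask
Reagents that add atoms: 2-iodoxybenzoic acid (11), O=C1OI(=O)(O)c2ccccc12
Why: Each phenol oxygen exchanges onto the pentavalent iodine of 11 with loss of water, an iodine-bound oxygen is passed intramolecularly to the neighbouring ring carbon C3 while iodine drops to the trivalent state, and after rearomatisation the iodine-bound catechol collapses to the ortho-quinone and 2-iodobenzoic acid (monovalent iodine), so one equivalent of 11 serves each ring, and Na2S2O4 then reduces both quinone units of 12 to catechols. The closest known reaction type is the regioselective IBX oxidation of para-alkylphenols (tyrosol esters, protected tyrosines, 4-hydroxyphenylpropanoates) to ortho-quinones with reductive work-up to the catechols, run here on two identical and electronically isolated rings of one molecule. No ring closes and no stereocentre arises; the step forms only the two aryl C3–O bonds. Ortho selectivity is needed and is secured by the oxidant being bound to the phenol oxygen, by the chain occupying C1 (para) and by the equivalence of C3 and C5, which leaves one possible regioisomer per ring. Survival of the electrophilic quinones is also needed and is secured by all four nitrogens being amides or carbamates, by the low temperature and by reduction as soon as 10 is consumed, before a 4-alkyl-ortho-quinone can tautomerise to a para-quinone methide.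

Step 6
Reactants: 13 N4,N9-bis(tert-butoxycarbonyl)kukoamine A
Product: 15 kukoamine A (N1,N12-bis[3-(3,4-dihydroxyphenyl)propanoyl]spermine), via kukoamine A bis(hydrochloride) 14 (not isolated)
Conditions: HCl (4 M in 1,4-dioxane, degassed), Ar, 0 °C → rt; evaporate; then NaOMe (2.0 equiv), degassed MeOH, 0 °C, Ar; filter, Sephadex LH-20 (degassed MeOH)
Reagents that add atoms: none
Why: Acidolysis of tert-butyl carbamates (protonation, loss of the tert-butyl cation as 2-methylpropene, decarboxylation of the carbamic acid) leaves the secondary amides and the catechols untouched, the acidic medium and the exclusion of air keep the catechols from autoxidation, and two equivalents of NaOMe then remove exactly the two equivalents of HCl held by 14.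

Compound list (no compound has a stereocentre)
1 | spermine | NCCCNCCCCNCCCN | starting material
2 | ethyl trifluoroacetate | CCOC(=O)C(F)(F)F | starting material
3 | di-tert-butyl dicarbonate | CC(C)(C)OC(=O)OC(=O)OC(C)(C)C | starting material
4 | N1,N12-bis(trifluoroacetyl)spermine | O=C(NCCCNCCCCNCCCNC(=O)C(F)(F)F)C(F)(F)F | intermediate
5 | N4,N9-bis(tert-butoxycarbonyl)-N1,N12-bis(trifluoroacetyl)spermine | O=C(NCCCN(CCCCN(CCCNC(=O)C(F)(F)F)C(=O)OC(C)(C)C)C(=O)OC(C)(C)C)C(F)(F)F | intermediate
6 | N4,N9-bis(tert-butoxycarbonyl)spermine | NCCCN(CCCCN(CCCN)C(=O)OC(C)(C)C)C(=O)OC(C)(C)C | intermediate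
7 | 3-(4-hydroxyphenyl)propanoic acid | O=C(O)CCc1ccc(O)cc1 | starting material
8 | N-hydroxysuccinimide | ON1C(=O)CCC1=O | starting material
9 | 2,5-dioxopyrrolidin-1-yl 3-(4-hydroxyphenyl)propanoate | O=C(CCc1ccc(O)cc1)ON1C(=O)CCC1=O | intermediate
10 | N4,N9-bis(tert-butoxycarbonyl)-N1,N12-bis[3-(4-hydroxyphenyl)propanoyl]spermine | O=C(CCc1ccc(O)cc1)NCCCN(CCCCN(CCCNC(=O)CCc1ccc(O)cc1)C(=O)OC(C)(C)C)C(=O)OC(C)(C)C | intermediate
11 | 2-iodoxybenzoic acid (IBX; 1-hydroxy-1,2-benziodoxol-3(1H)-one 1-oxide) | O=C1OI(=O)(O)c2ccccc12 | starting material
12 | N4,N9-bis(tert-butoxycarbonyl)-N1,N12-bis[3-(3,4-dioxocyclohexa-1,5-dien-1-yl)propanoyl]spermine (bis(ortho-quinone)) | O=C(CCC1=CC(=O)C(=O)C=C1)NCCCN(CCCCN(CCCNC(=O)CCC1=CC(=O)C(=O)C=C1)C(=O)OC(C)(C)C)C(=O)OC(C)(C)C | intermediate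
13 | N4,N9-bis(tert-butoxycarbonyl)kukoamine A | O=C(CCc1ccc(O)c(O)c1)NCCCN(CCCCN(CCCNC(=O)CCc1ccc(O)c(O)c1)C(=O)OC(C)(C)C)C(=O)OC(C)(C)C | intermediate
14 | kukoamine A bis(hydrochloride) | O=C(CCc1ccc(O)c(O)c1)NCCCNCCCCNCCCNC(=O)CCc1ccc(O)c(O)c1.Cl.Cl | intermediate
15 | kukoamine A | O=C(CCc1ccc(O)c(O)c1)NCCCNCCCCNCCCNC(=O)CCc1ccc(O)c(O)c1 | target

Total step count: 6.
Longest linear sequence: 5 (steps 1, 2, 4, 5 and 6 from spermine). Step 3 is a one-step side branch.

Steps most likely to fail

Step 5. The two rings may convert unevenly. The 4-alkyl-ortho-quinone units may also decay before reduction, by tautomerisation to quinone methides, by addition of methanol or hydrogensulfite, or by oligomerisation.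
- The fallback sets out from 10, comes back at 13 and passes through no quinone.
- Magnesium-phenoxide-directed ortho-formylation (MgCl2, Et3N, paraformaldehyde, MeCN, reflux; Casnati–Skattebøl formylation) places a formyl group on C3 of each ring. This gives N4,N9-bis(tert-butoxycarbonyl)-N1,N12-bis[3-(3-formyl-4-hydroxyphenyl)propanoyl]spermine F1.
- A Dakin oxidation (30% H2O2, NaOH, THF–H2O, 0 °C, Ar) then turns each formyl group into a hydroxyl group by aryl migration and hydrolysis of the aryl formate. This delivers 13.

Step 6. The tert-butyl cation set free may alkylate the electron-rich catechol rings. The catechols may also autoxidise while they are handled in the deprotection and the neutralisation.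
- The fallback sets out from 13 and comes back at 14.
- Peracetylation (Ac2O, pyridine, CH2Cl2, 0 °C → rt) gives the air-stable, ring-deactivated N4,N9-bis(tert-butoxycarbonyl)-N1,N12-bis[3-(3,4-diacetoxyphenyl)propanoyl]spermine F2, which can be purified at leisure.
- Degassed HCl in MeOH (from AcCl and MeOH, rt, Ar) first cleaves the carbamates while the rings are still esterified and methanol is there to take up the cation. It then methanolyses the four aryl acetates to give 14.
- 14 is neutralised as in step 6.

Step 1. Discrimination between primary and secondary nitrogens may be imperfect. The result would be a statistical mixture of under- and over-trifluoroacetylated species that is carried into the Boc protection.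
- The fallback needs no such discrimination, because the chain is built with the nitrogens already differentiated.
- It sets out from 3, the only numbered input it keeps. Commercial butane-1,4-diamine and acrylonitrile take the place of 1 and 2. It comes back at 6.
- Twofold aza-Michael addition of butane-1,4-diamine to acrylonitrile (2 equiv, EtOH, 0 °C → rt) gives 3,3'-(butane-1,4-diyldiimino)dipropanenitrile F3.
- Treatment with 3 (CH2Cl2, rt) gives di-tert-butyl butane-1,4-diylbis[(2-cyanoethyl)carbamate] F4.
- Hydrogenation of both nitriles (H2, Raney Ni, NH3 in MeOH) gives 6.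

Further compounds
F1 | step 5 | N4,N9-bis(tert-butoxycarbonyl)-N1,N12-bis[3-(3-formyl-4-hydroxyphenyl)propanoyl]spermine | O=C(CCc1ccc(O)c(C=O)c1)NCCCN(CCCCN(CCCNC(=O)CCc1ccc(O)c(C=O)c1)C(=O)OC(C)(C)C)C(=O)OC(C)(C)C
F2 | step 6 | N4,N9-bis(tert-butoxycarbonyl)-N1,N12-bis[3-(3,4-diacetoxyphenyl)propanoyl]spermine | CC(=O)Oc1ccc(CCC(=O)NCCCN(CCCCN(CCCNC(=O)CCc2ccc(OC(C)=O)c(OC(C)=O)c2)C(=O)OC(C)(C)C)C(=O)OC(C)(C)C)cc1OC(C)=O
F3 | step 1 | 3,3'-(butane-1,4-diyldiimino)dipropanenitrile | N#CCCNCCCCNCCC#N
F4 | step 1 | di-tert-butyl butane-1,4-diylbis[(2-cyanoethyl)carbamate] | N#CCCN(CCCCN(CCC#N)C(=O)OC(C)(C)C)C(=O)OC(C)(C)C
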